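**Strategy.** Everything rests on cutting the side chain (C1' = ring-bound CH2, up to C16') at C4'–C5' and, inside the C5'–C16' piece, at C6'–C7'. C7' is a methyl-bearing CH with no heteroatom within reach, so an orthoester Claisen rearrangement forms C6'–C7' and sets C7' in one operation, relaying chirality from a temporary (S)-carbinol at C9' across an E C7'=C8' alkene. Its precursor is the (E)-propenyl carbinol 6, made from (R)-citronellal, which supplies C11'. C3' comes from (R)-2-methylglycidol; the quinone ring, the only ring, is unmasked last from its hydroquinone dimethyl ether.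

Key step: step 5

Remark on the chemistry: the aryl nucleophile has to open the oxirane CH2 of (R)-2-methylglycidol and the chain has to bond later to its former CH2OH carbon. In this order the (R)-enantiomer leads to 3'R, and the C–O bond of the quaternary centre is never broken. The given structures are stereochemically consistent with this order and with an (S,S)-configured transfer-hydrogenation catalyst.

Assumption: (R)-citronellal, (R)-2-methylglycidol and 0.5 M prop-1-ynylmagnesium bromide in THF are bought, the first two in high enantiomeric purity.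

**Route**

Step 1
Reactants: 1 (R)-citronellal; 2 prop-1-ynylmagnesium bromide
Product: 3 (4RS,6R)-6,10-dimethylundec-9-en-2-yn-4-ol (both C4 epimers)
Conditions: 2 (1.2 equiv), THF, −78 → 0 °C; aq NH4Cl
Reagents that add atoms: 2 prop-1-ynylmagnesium bromide, CC#C[Mg]Br
Why: Grignard 1,2-addition of a weakly basic alkynyl nucleophile to the enolisable aldehyde should be clean; the C11' centre of 1 is not involved, and the carbinol epimer mixture is irrelevant because step 2 removes that centre.

Step 2
Reactants: 3 (4RS,6R)-6,10-dimethylundec-9-en-2-yn-4-ol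
Product: 4 (6R)-6,10-dimethylundec-9-en-2-yn-4-one
Conditions: Dess–Martin periodinane, CH2Cl2, 0 °C → rt
Reagents that add atoms: none
Why: Dess–Martin oxidation of a secondary propargylic alcohol should give the ynone without isomerisation; the stereocentre is β to the carbonyl and cannot epimerise, and the trisubstituted alkene is inert.

Step 3
Reactants: 4 (6R)-6,10-dimethylundec-9-en-2-yn-4-one
Product: 5 (4S,6R)-6,10-dimethylundec-9-en-2-yn-4-ol
Conditions: RuCl[(S,S)-TsDPEN](p-cymene) (1 mol %), KOH (2 mol %), i-PrOH, 25 °C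
Reagents that add atoms: none
Why: Noyori asymmetric transfer hydrogenation of an α,β-acetylenic ketone, in which the alkynyl group takes the place of the aryl group of an aryl ketone, so the (S,S)-catalyst should deliver hydride to the face that gives the (S)-carbinol (C9'); reagent control should override the remote C11' centre, and the isolated alkene is not reduced.

Step 4
Reactants: 5 (4S,6R)-6,10-dimethylundec-9-en-2-yn-4-ol
Product: 6 (2E,4S,6R)-6,10-dimethylundeca-2,9-dien-4-ol
Conditions: LiAlH4, THF, 0 °C → reflux; then H2O, 15% aq NaOH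
Reagents that add atoms: none
Why: hydroxyl-directed trans-hydroalumination of a propargylic alcohol, with hydride delivered from the alkoxyaluminate to the distal alkyne carbon, should give only the E-alkene after protonolysis; the carbinol centre and the isolated trisubstituted alkene are untouched.

Step 5
Reactants: 6 (2E,4S,6R)-6,10-dimethylundeca-2,9-dien-4-ol; 7 triethyl orthoacetate
Product: 10 ethyl (3S,4E,7R)-3,7,11-trimethyldodeca-4,10-dienoate, via mixed orthoester 8 (not isolated), via ketene acetal 9 (not isolated)
Conditions: 7 (6 equiv), EtCO2H (5 mol %), 135–140 °C, EtOH distilled off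
Reagents that add atoms: 7 triethyl orthoacetate, CC(OCC)(OCC)OCC
Why: Acid-catalysed exchange of one ethoxy group of 7 for the carbinol gives 8, loss of ethanol gives ketene acetal 9, and 9 undergoes a concerted suprafacial [3,3]-sigmatropic shift in which the C6'–C7' bond forms as the C9'–O bond breaks. This is the Johnson–Claisen (orthoester Claisen) rearrangement, well established for secondary (E)-allylic alcohols. No ring is closed, since the six-membered array exists only in the transition state. The new C7' centre is controlled by the C9' carbinol configuration: in the chair the C10' chain on the carbinol carbon sits equatorial, so with the (S)-carbinol and the E-propenyl unit the acetate carbon bonds to the C7' face on the side of the departing oxygen, which gives 3S in 10 (7'R after saturation). The step needs complete 1,3-transfer of chirality and an E C8'=C9' alkene; both should follow from the equatorial preference in the chair, from the enantiopurity at C9' set in step 3 and from the E geometry set in step 4. The C11' centre and the isopropylidene alkene are spectators under the weakly acidic conditions, and the stereogenic oxygen is consumed.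

Step 6
Reactants: 10 ethyl (3S,4E,7R)-3,7,11-trimethyldodeca-4,10-dienoate
Product: 11 ethyl (3R,7R)-3,7,11-trimethyldodecanoate
Conditions: H2 (1–3 atm), PtO2 (2 mol %), EtOAc, rt
Reagents that add atoms: none
Why: heterogeneous catalytic hydrogenation should saturate both alkenes and leave the ester alone; platinum is chosen over palladium because it causes little double-bond migration, so the allylic C7' centre should not be scrambled, and its descriptor changes from S to R only through the change in CIP priorities.

Step 7
Reactants: 11 ethyl (3R,7R)-3,7,11-trimethyldodecanoate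
Product: 12 (3R,7R)-3,7,11-trimethyldodecan-1-ol
Conditions: LiAlH4, THF, 0 °C → rt; then H2O, 15% aq NaOH
Reagents that add atoms: none
Why: LiAlH4 reduction of an ester to the primary alcohol; no stereocentre is α to the carbonyl, so nothing can epimerise.

Step 8
Reactants: 12 (3R,7R)-3,7,11-trimethyldodecan-1-ol
Product: 13 (3R,7R)-1-bromo-3,7,11-trimethyldodecane
Conditions: CBr4, PPh3, CH2Cl2, 0 °C → rt
Reagents that add atoms: tetrabromomethane, BrC(Br)(Br)Br
Why: Appel bromination, an SN2 displacement of the oxyphosphonium group at a primary carbon under neutral conditions, far from both stereocentres.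

Step 9
Reactants: 14 2,3,5-trimethylhydroquinone
Product: 15 1,4-dimethoxy-2,3,5-trimethylbenzene
Conditions: Me2SO4 (2.5 equiv), K2CO3, acetone, reflux, N2
Reagents that add atoms: dimethyl sulfate, COS(=O)(=O)OC
Why: Williamson O-methylation of both phenols; the inert atmosphere should prevent oxidation of the hydroquinone to the quinone under base.

Step 10
Reactants: 15 1,4-dimethoxy-2,3,5-trimethylbenzene
Product: 16 1-(chloromethyl)-2,5-dimethoxy-3,4,6-trimethylbenzene
Conditions: (CH2O)n, conc. aq HCl, HCl (g), 1,4-dioxane, 60 °C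
Reagents that add atoms: formaldehyde (as paraformaldehyde), C=O; hydrogen chloride, Cl
Why: Blanc chloromethylation, an electrophilic aromatic substitution at the only free position of an electron-rich arene, so the regiochemistry is unambiguous.

Step 11
Reactants: 16 1-(chloromethyl)-2,5-dimethoxy-3,4,6-trimethylbenzene; 17 (R)-2-methylglycidol
Product: 19 (2S)-4-(2,5-dimethoxy-3,4,6-trimethylphenyl)-2-methylbutane-1,2-diol, via benzylic Grignard reagent 18 (not isolated)
Conditions: Mg (I2-activated), THF, 0 °C, slow addition of 16 (2.3 equiv relative to 17); then 17, CuI (10 mol %), −30 → 0 °C; aq NH4Cl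
Reagents that add atoms: 17 (R)-2-methylglycidol, OC[C@@]1(C)OC1
Why: magnesium insertion into the benzylic chloride, then copper-catalysed SN2 opening of the terminal epoxide at its unsubstituted CH2 (one equivalent of 18 is spent on the hydroxyl), forms the C1'–C2' bond; the quaternary C3' carbon is not attacked and keeps its configuration (descriptor R → S by CIP only), and Payne isomerisation of the alkoxide of 17 is degenerate and returns the same enantiomer.

Step 12
Reactants: 19 (2S)-4-(2,5-dimethoxy-3,4,6-trimethylphenyl)-2-methylbutane-1,2-diol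
Product: 21 (2S)-2-[2-(2,5-dimethoxy-3,4,6-trimethylphenyl)ethyl]-2-methyloxirane, via primary tosylate 20 (not isolated)
Conditions: TsCl (1.1 equiv), Et3N, DMAP (cat.), CH2Cl2, 0 °C; then K2CO3, MeOH, rt
Reagents that add atoms: none
Why: selective sulfonylation of the primary over the tertiary hydroxyl, then intramolecular Williamson closure (3-exo-tet) by the tertiary alkoxide; the C3'–O bond is not broken, so the configuration is retained.

Step 13
Reactants: 13 (3R,7R)-1-bromo-3,7,11-trimethyldodecane; 21 (2S)-2-[2-(2,5-dimethoxy-3,4,6-trimethylphenyl)ethyl]-2-methyloxirane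
Product: 23 (3R,7R,11R)-1-(2,5-dimethoxy-3,4,6-trimethylphenyl)-3,7,11,15-tetramethylhexadecan-3-ol, via alkyl Grignard reagent 22 (not isolated)
Conditions: Mg, THF, 40 °C (13, 1.5 equiv); then 21, CuI (10 mol %), THF, −30 → 0 °C; aq NH4Cl
Reagents that add atoms: none
Why: Grignard formation from a saturated primary bromide and copper-catalysed SN2 opening of the 2,2-disubstituted epoxide at its CH2 terminus should form the C4'–C5' bond and release the tertiary C3' alcohol; none of the three stereocentres takes part.

Step 14
Reactants: 23 (3R,7R,11R)-1-(2,5-dimethoxy-3,4,6-trimethylphenyl)-3,7,11,15-tetramethylhexadecan-3-ol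
Product: 24 α-tocopherylquinone, 2-[(3R,7R,11R)-3-hydroxy-3,7,11,15-tetramethylhexadecyl]-3,5,6-trimethylcyclohexa-2,5-diene-1,4-dione
Conditions: (NH4)2Ce(NO3)6 (2.5 equiv), MeCN–H2O (2:1), 0 °C
Reagents that add atoms: water, O
Why: oxidative demethylation of a para-dimethoxyarene by (NH4)2Ce(NO3)6 (two one-electron oxidations, addition of water, loss of methanol) should give the quinone; the tertiary alcohol and the saturated chain are inert and no stereocentre is touched.

**Compound list**

1 | (R)-citronellal, (3R)-3,7-dimethyloct-6-enal | O=CC[C@H](C)CCC=C(C)C | starting material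
2 | prop-1-ynylmagnesium bromide | CC#C[Mg]Br | starting material
3 | (4RS,6R)-6,10-dimethylundec-9-en-2-yn-4-ol (both C4 epimers) | CC#CC(O)C[C@H](C)CCC=C(C)C | intermediate
4 | (6R)-6,10-dimethylundec-9-en-2-yn-4-one | CC#CC(=O)C[C@H](C)CCC=C(C)C | intermediate
5 | (4S,6R)-6,10-dimethylundec-9-en-2-yn-4-ol | CC#C[C@@H](O)C[C@H](C)CCC=C(C)C | intermediate
6 | (2E,4S,6R)-6,10-dimethylundeca-2,9-dien-4-ol | C/C=C/[C@@H](O)C[C@H](C)CCC=C(C)C | intermediate
7 | triethyl orthoacetate | CC(OCC)(OCC)OCC | starting material
8 | (2E,4S,6R)-4-(1,1-diethoxyethoxy)-6,10-dimethylundeca-2,9-diene (mixed orthoester) | CC(OCC)(OCC)O[C@H](/C=C/C)C[C@H](C)CCC=C(C)C | intermediate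
9 | (2E,4S,6R)-4-[(1-ethoxyethenyl)oxy]-6,10-dimethylundeca-2,9-diene (ketene acetal) | C=C(OCC)O[C@H](/C=C/C)C[C@H](C)CCC=C(C)C | intermediate
10 | ethyl (3S,4E,7R)-3,7,11-trimethyldodeca-4,10-dienoate | CCOC(=O)C[C@H](C)/C=C/C[C@H](C)CCC=C(C)C | intermediate
11 | ethyl (3R,7R)-3,7,11-trimethyldodecanoate | CCOC(=O)C[C@H](C)CCC[C@H](C)CCCC(C)C | intermediate
12 | (3R,7R)-3,7,11-trimethyldodecan-1-ol | OCC[C@H](C)CCC[C@H](C)CCCC(C)C | intermediate
13 | (3R,7R)-1-bromo-3,7,11-trimethyldodecane | BrCC[C@H](C)CCC[C@H](C)CCCC(C)C | intermediate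
14 | 2,3,5-trimethylhydroquinone, 2,3,5-trimethylbenzene-1,4-diol | Cc1cc(O)c(C)c(C)c1O | starting material
15 | 1,4-dimethoxy-2,3,5-trimethylbenzene | COc1cc(C)c(OC)c(C)c1C | intermediate
16 | 1-(chloromethyl)-2,5-dimethoxy-3,4,6-trimethylbenzene | COc1c(C)c(C)c(OC)c(C)c1CCl | intermediate
17 | (R)-2-methylglycidol, [(2R)-2-methyloxiran-2-yl]methanol | OC[C@@]1(C)OC1 | starting material
18 | (2,5-dimethoxy-3,4,6-trimethylbenzyl)magnesium chloride | COc1c(C)c(C)c(OC)c(C)c1C[Mg]Cl | intermediate
19 | (2S)-4-(2,5-dimethoxy-3,4,6-trimethylphenyl)-2-methylbutane-1,2-diol | COc1c(C)c(C)c(OC)c(C)c1CC[C@](C)(O)CO | intermediate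
20 | (2S)-4-(2,5-dimethoxy-3,4,6-trimethylphenyl)-2-hydroxy-2-methylbutyl 4-methylbenzenesulfonate | COc1c(C)c(C)c(OC)c(C)c1CC[C@](C)(O)COS(=O)(=O)c1ccc(C)cc1 | intermediate
21 | (2S)-2-[2-(2,5-dimethoxy-3,4,6-trimethylphenyl)ethyl]-2-methyloxirane | COc1c(C)c(C)c(OC)c(C)c1CC[C@@]1(C)CO1 | intermediate
22 | [(3R,7R)-3,7,11-trimethyldodecyl]magnesium bromide | Br[Mg]CC[C@H](C)CCC[C@H](C)CCCC(C)C | intermediate
23 | (3R,7R,11R)-1-(2,5-dimethoxy-3,4,6-trimethylphenyl)-3,7,11,15-tetramethylhexadecan-3-ol | COc1c(C)c(C)c(OC)c(C)c1CC[C@](C)(O)CCC[C@H](C)CCC[C@H](C)CCCC(C)C | intermediate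
24 | α-tocopherylquinone, 2-[(3R,7R,11R)-3-hydroxy-3,7,11,15-tetramethylhexadecyl]-3,5,6-trimethylcyclohexa-2,5-diene-1,4-dione | CC1=C(C)C(=O)C(CC[C@](C)(O)CCC[C@H](C)CCC[C@H](C)CCCC(C)C)=C(C)C1=O | target

**Count and risks**

Total step count: 14. Longest linear sequence: 10 steps (steps 1–8, 13, 14); the aryl branch (steps 9–12) joins at step 13.

Steps most likely to fail:

1. Step 11. The benzylic halide may homocouple during magnesium insertion, and reagent is lost to protonation, so the opening of 17 may stall. Fallback, setting out from 16 and coming back at 19: 16 is used as the electrophile instead. The dianion of 2-methylprop-2-en-1-ol (n-BuLi, TMEDA, Et2O) is alkylated at carbon by 16 to give 2-[2-(2,5-dimethoxy-3,4,6-trimethylphenyl)ethyl]prop-2-en-1-ol F1. Sharpless asymmetric epoxidation (Ti(OiPr)4, L-(+)-diethyl tartrate, t-BuOOH, 4 Å sieves, CH2Cl2, −20 °C) should then give [(2S)-2-[2-(2,5-dimethoxy-3,4,6-trimethylphenyl)ethyl]oxiran-2-yl]methanol F2. LiAlH4 in THF opens the oxirane of F2 at its CH2 and gives diol 19. C3' is then set by the tartrate and not by 17.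

2. Step 13. Attack at the neopentyl-type CH2 of 21 may be slow, which lets magnesium halide open the oxirane or rearrange it. Fallback, setting out from 13 and coming back at 23: 13 and NaO2SPh in DMF give [(3R,7R)-3,7,11-trimethyldodecyl]sulfonylbenzene F3. Its α-lithio derivative (n-BuLi, THF–DMPU, 0 °C → rt) opens 21 at the CH2 terminus to give (3S,5RS,7R,11R)-5-(benzenesulfonyl)-1-(2,5-dimethoxy-3,4,6-trimethylphenyl)-3,7,11,15-tetramethylhexadecan-3-ol F4 (C5 epimers; C3 has the same spatial arrangement as in 23, and only its descriptor changes). Reductive desulfonylation with sodium amalgam, Na(Hg), and Na2HPO4 in MeOH gives 23.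

3. Step 5. The allylic orthoester may partly ionise, which would erode the transfer of chirality, or acid-mediated elimination may occur at 140 °C. Fallback, setting out from 6 and coming back at 10, by an Ireland–Claisen rearrangement under basic, low-temperature conditions: 6 is acetylated (Ac2O, pyridine, DMAP) to (2E,4S,6R)-6,10-dimethylundeca-2,9-dien-4-yl acetate F5. LDA and Me3SiCl in THF at −78 °C give the silyl ketene acetal (2E,4S,6R)-6,10-dimethyl-4-[[1-(trimethylsilyloxy)ethenyl]oxy]undeca-2,9-diene F6. On warming, F6 should rearrange through the same chair to trimethylsilyl (3S,4E,7R)-3,7,11-trimethyldodeca-4,10-dienoate F7, and aqueous work-up gives (3S,4E,7R)-3,7,11-trimethyldodeca-4,10-dienoic acid F8. EtI and K2CO3 in DMF convert F8 into 10.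

Further compounds
F1 | step 11 | 2-[2-(2,5-dimethoxy-3,4,6-trimethylphenyl)ethyl]prop-2-en-1-ol | COc1c(C)c(C)c(OC)c(C)c1CCC(=C)CO
F2 | step 11 | [(2S)-2-[2-(2,5-dimethoxy-3,4,6-trimethylphenyl)ethyl]oxiran-2-yl]methanol | COc1c(C)c(C)c(OC)c(C)c1CC[C@]1(CO)CO1
F3 | step 13 | [(3R,7R)-3,7,11-trimethyldodecyl]sulfonylbenzene | O=S(=O)(CC[C@H](C)CCC[C@H](C)CCCC(C)C)c1ccccc1
F4 | step 13 | (3S,5RS,7R,11R)-5-(benzenesulfonyl)-1-(2,5-dimethoxy-3,4,6-trimethylphenyl)-3,7,11,15-tetramethylhexadecan-3-ol | COc1c(C)c(C)c(OC)c(C)c1CC[C@](C)(O)CC(C[C@H](C)CCC[C@H](C)CCCC(C)C)S(=O)(=O)c1ccccc1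
F5 | step 5 | (2E,4S,6R)-6,10-dimethylundeca-2,9-dien-4-yl acetate | CC(=O)O[C@H](/C=C/C)C[C@H](C)CCC=C(C)C
F6 | step 5 | (2E,4S,6R)-6,10-dimethyl-4-[[1-(trimethylsilyloxy)ethenyl]oxy]undeca-2,9-diene | C=C(O[Si](C)(C)C)O[C@H](/C=C/C)C[C@H](C)CCC=C(C)C
F7 | step 5 | trimethylsilyl (3S,4E,7R)-3,7,11-trimethyldodeca-4,10-dienoate | C[Si](C)(C)OC(=O)C[C@H](C)/C=C/C[C@H](C)CCC=C(C)C
F8 | step 5 | (3S,4E,7R)-3,7,11-trimethyldodeca-4,10-dienoic acid | OC(=O)C[C@H](C)/C=C/C[C@H](C)CCC=C(C)C
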